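**Plan**

1. Locants follow labdane numbering (ring A: C1, C2, C3, C4, C5, C10; ring B: C5 to C10; chain C11 to C16). The target is A/B-cis: H5, H9 and the C10 methyl lie on one face, the C9 chain and the C2 ester oxygen on the other.
2. Cuts, in retrosynthetic order: C15 acid to primary alcohol; C2–O ester; C2 carbinol to ketone; C10–CH3 (conjugate addition to a C1=C10 enone); excision of C1, which contracts ring A to the cyclopentanone C2/C3/C4/C5/C10; then C9–C10 and C5–C6 (Diels–Alder).
3. Enabling feature: C2 is the only oxygenated ring carbon and is separated from the quaternary C10 by the methylene C1. Without C1 the C2 carbonyl sits on C10, so ring A minus C1 is a cyclopentenone whose C10=C5 bond is a dienophile for ring B. Re-inserting C1 between C2 and C10 restores ring A and moves C10 from α to β of the carbonyl.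
4. Forward: diene from (R)-citronellol (its ten carbons become C7–C9 and C11–C17); ring B by endo cycloaddition onto 4,4-dimethylcyclopent-2-enone; ring A by one-carbon enlargement of the five-membered ring; enone; angular methyl; C2 reduction; angeloylation; C15 oxidation.
5. Stereochemistry: C13 from (R)-citronellol; C5 and C9 from the catalyst-controlled endo cycloaddition; C10 from cuprate addition cis to H5 and anti to the C9 chain; C2 from thermodynamic (equatorial) reduction; the (Z)-ester from angelic acid.

Key step: step 5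

Catalyst in step 4: the prolinol-derived cationic oxazaborolidine has to direct the diene to the Re face of the enone α-carbon (C10). One calibration run settles the choice of catalyst enantiomer.

**Route**

Step 1
Reactants: 1 (R)-citronellol
Product: 2 (R)-citronellyl triisopropylsilyl ether
Conditions: i-Pr3SiCl, imidazole, DMF, 0 °C → rt
Reagents that add atoms: triisopropylsilyl chloride, CC(C)[Si](Cl)(C(C)C)C(C)C
Why: Standard silyl ether protection of a primary alcohol; the triisopropylsilyl group should survive the Lewis acid, organolithium and dissolving-metal steps, and C13 is not touched.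

Step 2
Reactants: 2 (R)-citronellyl triisopropylsilyl ether
Product: 4 (2E,6R)-2,6-dimethyl-8-(triisopropylsilyloxy)oct-2-enal, via allylic alcohol 3 (not isolated)
Conditions: SeO2 (0.3 equiv), t-BuOOH, salicylic acid (cat.), CH2Cl2, rt; filtration; then MnO2, CH2Cl2, rt
Reagents that add atoms: tert-butyl hydroperoxide, CC(C)(C)OO (source of the oxygen atom, passed on by catalytic selenium dioxide, O=[Se]=O)
Why: SeO2 allylic oxidation (ene reaction, then 2,3-sigmatropic shift) attacks the (E)-methyl of a trisubstituted gem-dimethyl olefin selectively, and MnO2 should complete the oxidation of the allylic alcohol to the (E)-enal.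

Step 3
Reactants: 4 (2E,6R)-enal
Product: 5 (3R,6E)-3,7-dimethylnona-6,8-dienyl triisopropylsilyl ether (the diene)
Conditions: Ph3PCH3Br, KOtBu, THF, 0 °C; then 4, 0 °C → rt
Reagents that add atoms: methyltriphenylphosphonium bromide, C[P+](c1ccccc1)(c1ccccc1)c1ccccc1.[Br-]
Why: Wittig methylenation of the enal should give the 1,3-diene (new carbon = C6) without touching the (E)-trisubstituted double bond.

Step 4
Reactants: 5 the diene; 6 4,4-dimethylcyclopent-2-en-1-one
Product: 7 (3aS,7S,7aS)-3,3,6-trimethyl-7-[(3R)-3-methyl-5-(triisopropylsilyloxy)pentyl]-2,3,3a,4,7,7a-hexahydro-1H-inden-1-one (cis-hydrindanone; H5, H9, H10 all cis)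
Conditions: 3,3-diphenyl-1-(o-tolyl)tetrahydro-1H,3H-pyrrolo[1,2-c][1,3,2]oxazaborole (20 mol %, whichever enantiomer leads to 7) activated with AlBr3 (16 mol %), CH2Cl2, −40 → −20 °C
Reagents that add atoms: none
Why: Catalytic enantioselective Diels–Alder reaction of a 2-cycloalkenone: the substituted diene terminus C9 bonds to the α-carbon C10 and the free terminus C6 to the hindered β-carbon C5 (ortho rule), the Alder endo mode places the C9 chain cis to the ring A bonds so that H5, H9 and H10 come out all-cis, and the carbonyl-bound cationic oxazaborolidine (α-C–H···O contact) should block one face so that the diene adds to the Re face of C10, which sets C5 and C9 in absolute terms.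

Step 5
Reactants: 7 cis-hydrindanone
Product: 11 ring-enlarged trimethylsilyl enol ether (4aS,8S,8aS; O–C2=C1), via lithium dibromomethyl alkoxide 8 (not isolated), via lithium oxido carbenoid 9 (not isolated), via ring-enlarged lithium enolate 10 (not isolated)
Conditions: CH2Br2, lithium 2,2,6,6-tetramethylpiperidide (LiTMP) added to 7 in THF, −78 °C; then n-BuLi, −78 → −40 °C; then Me3SiCl, Et3N, −78 °C → rt; non-aqueous work-up
Reagents that add atoms: dibromomethane, BrCBr; chlorotrimethylsilane, C[Si](C)(C)Cl
Why: Dibromomethyllithium adds to the C2 carbonyl of 7 to give alkoxide 8, bromine–lithium exchange turns it into the β-oxido carbenoid 9, and the C2–C10 bond then shifts to the carbenoid carbon with loss of LiBr, so that the new carbon C1 is inserted between C2 and C10 and the five-membered ring becomes ring A as the lithium enolate 10 (O–C2=C1), which is silylated in the flask. The closest known reaction type is the β-oxido carbenoid homologation of 2-substituted cycloalkanones to the next higher 2-substituted cycloalkanones. No ring is closed: the six-membered ring arises by a 1,2-alkyl shift (one-carbon ring enlargement) inside the existing bicycle. No stereocenter is created: C10 migrates with retention, C5 and C9 are untouched, and the carbinol centre of 8 is destroyed again, so both epimers of 8 converge. The step needs migration of the methine C10 and not of the methylene C3, which the higher migratory aptitude of the more substituted α-carbon in this rearrangement should secure, and it needs the enolate on the C1 side, which is inherent because C1 is the former carbenoid carbon. This regiodefined enolate places C10 β to the carbonyl, the position from which the angular methyl is introduced.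

Step 6
Reactants: 11 ring-enlarged trimethylsilyl enol ether
Product: 12 (4aR,8R)-4,4,7-trimethyl-8-[(3R)-3-methyl-5-(triisopropylsilyloxy)pentyl]-4,4a,5,8-tetrahydronaphthalen-2(3H)-one (C1=C10 enone)
Conditions: Pd(OAc)2 (1.1 equiv), MeCN, rt
Reagents that add atoms: none
Why: Saegusa–Ito oxidation: palladium diacetate should palladate the regiodefined silyl enol ether at C1, and β-hydride elimination of H10 gives the C1=C10 enone, removing the C10 stereocenter on purpose.

Step 7
Reactants: 12 C1=C10 enone
Product: 14 (4aR,8R,8aS)-4,4,7,8a-tetramethyl-8-[(3R)-3-methyl-5-(triisopropylsilyloxy)pentyl]-3,4,4a,5,8,8a-hexahydronaphthalen-2(1H)-one (cis-fused ketone), via trimethylsilyl enol ether 13 (not isolated)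
Conditions: MeLi, CuI, THF/Et2O, −40 °C (Me2CuLi); then 12, Me3SiCl, −78 → −30 °C; then K2CO3, MeOH, 0 °C
Reagents that add atoms: methyllithium, C[Li] (delivered as Me2CuLi)
Why: Silyl-accelerated cuprate conjugate addition to a 1(10)-octalen-2-one: axial attack at C10 on the face anti to the C9 chain should give the cis-fused decalone (methyl cis to H5, axial on ring A and equatorial on ring B), the usual outcome for this enone class, and so sets C10 as S.

Step 8
Reactants: 14 cis-fused ketone
Product: 15 (2S,4aR,8R,8aS)-4,4,7,8a-tetramethyl-8-[(3R)-3-methyl-5-(triisopropylsilyloxy)pentyl]-1,2,3,4,4a,5,8,8a-octahydronaphthalen-2-ol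
Conditions: Li, liquid NH3, THF, MeOH, −78 °C; then NH4Cl
Reagents that add atoms: none
Why: Dissolving-metal reduction of the ketone should give the thermodynamically preferred equatorial alcohol, with oxygen trans to the syn-axial C10 and C4 methyls that block the axial position, which is the (2S) configuration; the isolated trisubstituted alkene and the silyl ether are inert.

Step 9
Reactants: 15 (2S)-alcohol; 16 angelic acid
Product: 18 (2S)-angelate silyl ether, via mixed anhydride 17 (not isolated)
Conditions: 16, 2,4,6-trichlorobenzoyl chloride, Et3N, toluene, rt; then 15, toluene, 80 °C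
Reagents that add atoms: none
Why: Yamaguchi esterification through the mixed anhydride without a nucleophilic catalyst should acylate the unhindered equatorial alcohol with retention at C2 and without Z to E isomerisation of the angelate.

Step 10
Reactants: 18 angelate silyl ether
Product: 19 (2S)-angelate primary alcohol
Conditions: HF·pyridine, pyridine, THF, 0 °C → rt
Reagents that add atoms: none
Why: Buffered fluoride desilylation should free the primary alcohol while the angelate ester and both alkenes stay intact.

Step 11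
Reactants: 19 angelate primary alcohol
Product: 21 target acid, via aldehyde 20 (not isolated)
Conditions: TEMPO (20 mol %), PhI(OAc)2 (2.2 equiv), MeCN/H2O (1:1), rt
Reagents that add atoms: water, O
Why: Oxoammonium (TEMPO) oxidation with PhI(OAc)2 in aqueous acetonitrile should take the primary alcohol through the aldehyde hydrate to the carboxylic acid without touching the alkenes, the ester or any stereocenter.

**Compound list**

1 | (R)-citronellol, (3R)-3,7-dimethyloct-6-en-1-ol | CC(C)=CCC[C@@H](C)CCO | starting material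
2 | [(3R)-3,7-dimethyloct-6-enyl]oxy-triisopropylsilane | CC(C)=CCC[C@@H](C)CCO[Si](C(C)C)(C(C)C)C(C)C | intermediate
3 | (2E,6R)-2,6-dimethyl-8-(triisopropylsilyloxy)oct-2-en-1-ol | OC/C(C)=C/CC[C@@H](C)CCO[Si](C(C)C)(C(C)C)C(C)C | intermediate (not isolated)
4 | (2E,6R)-2,6-dimethyl-8-(triisopropylsilyloxy)oct-2-enal | O=C/C(C)=C/CC[C@@H](C)CCO[Si](C(C)C)(C(C)C)C(C)C | intermediate
5 | [(3R,6E)-3,7-dimethylnona-6,8-dienyl]oxy-triisopropylsilane | C=C/C(C)=C/CC[C@@H](C)CCO[Si](C(C)C)(C(C)C)C(C)C | intermediate
6 | 4,4-dimethylcyclopent-2-en-1-one | O=C1C=CC(C)(C)C1 | starting material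
7 | (3aS,7S,7aS)-3,3,6-trimethyl-7-[(3R)-3-methyl-5-(triisopropylsilyloxy)pentyl]-2,3,3a,4,7,7a-hexahydro-1H-inden-1-one | O=C1CC(C)(C)[C@H]2CC=C(C)[C@@H](CC[C@@H](C)CCO[Si](C(C)C)(C(C)C)C(C)C)[C@@H]12 | intermediate
8 | lithium alkoxide of the dibromomethyl carbinol from 7 (carbinol carbon drawn as the epimer from attack anti to the C9 branch; both epimers converge) | [Li]O[C@@]1(C(Br)Br)CC(C)(C)[C@H]2CC=C(C)[C@@H](CC[C@@H](C)CCO[Si](C(C)C)(C(C)C)C(C)C)[C@@H]12 | intermediate (not isolated)
9 | lithium β-oxido carbenoid (bromo-lithio-methyl alkoxide; carbenoid carbon configurationally labile) | [Li]O[C@@]1(C([Li])Br)CC(C)(C)[C@H]2CC=C(C)[C@@H](CC[C@@H](C)CCO[Si](C(C)C)(C(C)C)C(C)C)[C@@H]12 | intermediate (not isolated)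
10 | lithium enolate (O–C2=C1) of the ring-enlarged (4aS,8S,8aS)-decalin-2-one | [Li]OC=1CC(C)(C)[C@H]2CC=C(C)[C@@H](CC[C@@H](C)CCO[Si](C(C)C)(C(C)C)C(C)C)[C@H]2C=1 | intermediate (not isolated)
11 | (4aS,8S,8aS)-4,4,7-trimethyl-8-[(3R)-3-methyl-5-(triisopropylsilyloxy)pentyl]-2-(trimethylsilyloxy)-3,4,4a,5,8,8a-hexahydronaphthalene | C[Si](C)(C)OC=1CC(C)(C)[C@H]2CC=C(C)[C@@H](CC[C@@H](C)CCO[Si](C(C)C)(C(C)C)C(C)C)[C@H]2C=1 | intermediate
12 | (4aR,8R)-4,4,7-trimethyl-8-[(3R)-3-methyl-5-(triisopropylsilyloxy)pentyl]-4,4a,5,8-tetrahydronaphthalen-2(3H)-one | O=C1CC(C)(C)[C@H]2CC=C(C)[C@@H](CC[C@@H](C)CCO[Si](C(C)C)(C(C)C)C(C)C)C2=C1 | intermediate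
13 | (4aR,8R,8aS)-4,4,7,8a-tetramethyl-8-[(3R)-3-methyl-5-(triisopropylsilyloxy)pentyl]-2-(trimethylsilyloxy)-3,4,4a,5,8,8a-hexahydronaphthalene | C[Si](C)(C)OC=1CC(C)(C)[C@H]2CC=C(C)[C@@H](CC[C@@H](C)CCO[Si](C(C)C)(C(C)C)C(C)C)[C@@]2(C)C=1 | intermediate (not isolated)
14 | (4aR,8R,8aS)-4,4,7,8a-tetramethyl-8-[(3R)-3-methyl-5-(triisopropylsilyloxy)pentyl]-3,4,4a,5,8,8a-hexahydronaphthalen-2(1H)-one | O=C1CC(C)(C)[C@H]2CC=C(C)[C@@H](CC[C@@H](C)CCO[Si](C(C)C)(C(C)C)C(C)C)[C@@]2(C)C1 | intermediate
15 | (2S,4aR,8R,8aS)-4,4,7,8a-tetramethyl-8-[(3R)-3-methyl-5-(triisopropylsilyloxy)pentyl]-1,2,3,4,4a,5,8,8a-octahydronaphthalen-2-ol | O[C@H]1CC(C)(C)[C@H]2CC=C(C)[C@@H](CC[C@@H](C)CCO[Si](C(C)C)(C(C)C)C(C)C)[C@@]2(C)C1 | intermediate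
16 | angelic acid, (Z)-2-methylbut-2-enoic acid | C/C=C(/C)C(=O)O | starting material
17 | (Z)-2-methylbut-2-enoic 2,4,6-trichlorobenzoic anhydride | C/C=C(/C)C(=O)OC(=O)c1c(Cl)cc(Cl)cc1Cl | intermediate (not isolated)
18 | (2S,4aR,8R,8aS)-4,4,7,8a-tetramethyl-8-[(3R)-3-methyl-5-(triisopropylsilyloxy)pentyl]-1,2,3,4,4a,5,8,8a-octahydronaphthalen-2-yl (Z)-2-methylbut-2-enoate | C/C=C(/C)C(=O)O[C@H]1CC(C)(C)[C@H]2CC=C(C)[C@@H](CC[C@@H](C)CCO[Si](C(C)C)(C(C)C)C(C)C)[C@@]2(C)C1 | intermediate
19 | (2S,4aR,8R,8aS)-8-[(3R)-5-hydroxy-3-methylpentyl]-4,4,7,8a-tetramethyl-1,2,3,4,4a,5,8,8a-octahydronaphthalen-2-yl (Z)-2-methylbut-2-enoate | C/C=C(/C)C(=O)O[C@H]1CC(C)(C)[C@H]2CC=C(C)[C@@H](CC[C@@H](C)CCO)[C@@]2(C)C1 | intermediate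
20 | (2S,4aR,8R,8aS)-4,4,7,8a-tetramethyl-8-[(3R)-3-methyl-5-oxopentyl]-1,2,3,4,4a,5,8,8a-octahydronaphthalen-2-yl (Z)-2-methylbut-2-enoate | C/C=C(/C)C(=O)O[C@H]1CC(C)(C)[C@H]2CC=C(C)[C@@H](CC[C@@H](C)CC=O)[C@@]2(C)C1 | intermediate (not isolated)
21 | (3R)-3-methyl-5-[(1R,4aR,7S,8aS)-2,5,5,8a-tetramethyl-7-{[(2Z)-2-methylbut-2-enoyl]oxy}-1,4,4a,5,6,7,8,8a-octahydronaphthalen-1-yl]pentanoic acid; in labdane locants (2S,5R,9R,10S,13R) | C/C=C(/C)C(=O)O[C@H]1CC(C)(C)[C@H]2CC=C(C)[C@@H](CC[C@@H](C)CC(=O)O)[C@@]2(C)C1 | target

**Totals**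

Total step count: 11.
Longest linear sequence: 11 steps (1 to 21); 6 and 16 are bought.

**Steps most likely to fail**

Step 4. The cycloaddition may be slow at the neopentyl β-carbon C5, so that the acid-sensitive diene oligomerises, and facial discrimination by the catalyst may be insufficient. Fallback: setting out from 5 and 6, the cycloaddition is run with the achiral Lewis acid EtAlCl2 (CH2Cl2, −78 → −20 °C). This should give the endo adduct as 7 and its ring diastereomer, the (3aR,7R,7aR)-hydrindanone F1, in comparable amounts. Because C13 makes the two diastereomers, they are parted by preparative chromatography on a chiral stationary phase, and 7 comes back to the route before step 5.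

Step 5. The methylene C3 may migrate in place of C10, or the carbenoid reagent may enolise 7 at C10 and not add to the carbonyl. Fallback: setting out from 7, thermodynamic silylation (Me3SiCl, Et3N, DMF, 100 °C) gives the tetrasubstituted trimethylsilyl enol ether F2 (O–C2=C10). Simmons–Smith cyclopropanation of this electron-rich double bond (Et2Zn, CH2I2, CH2Cl2, 0 °C) gives the siloxycyclopropane F3, in which the new methylene C1 bridges C2 and C10. FeCl3 in DMF (0 °C → rt) opens it by β-scission of the C2–C10 bond of the alkoxy radical to the ring-enlarged β-chloro ketone F4, and NaOAc in MeOH removes HCl. The sequence comes back to the route at enone 12 and replaces steps 5 and 6.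

Step 7. The 1,4-addition at the fully substituted C10 may be sluggish, with γ-deprotonation at the doubly allylic C9 and loss of its configuration as the competing process. Fallback: setting out from 12, Corey–Chaykovsky cyclopropanation with dimethylsulfoxonium methylide (Me3S(O)I, NaH, DMSO, 50 °C) gives the cyclopropyl ketone F5, with the methylene across C1–C10 on the face anti to the C9 chain. Dissolving-metal cleavage (Li, liquid NH3, THF, −78 °C, then NH4Cl) breaks the C1–CH2 bond, the one aligned with the carbonyl π system, and turns the bridging methylene into the angular methyl. This comes back to the route at ketone 14.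

**Further compounds**

F1 | step 4 | (3aR,7R,7aR)-3,3,6-trimethyl-7-[(3R)-3-methyl-5-(triisopropylsilyloxy)pentyl]-2,3,3a,4,7,7a-hexahydro-1H-inden-1-one (ring diastereomer of 7) | O=C1CC(C)(C)[C@@H]2CC=C(C)[C@H](CC[C@@H](C)CCO[Si](C(C)C)(C(C)C)C(C)C)[C@H]12
F2 | step 5 | trimethylsilyl enol ether of 7 toward the ring fusion (O–C2=C10; C5 and C9 as in 7) | C[Si](C)(C)OC=1CC(C)(C)[C@H]2CC=C(C)[C@@H](CC[C@@H](C)CCO[Si](C(C)C)(C(C)C)C(C)C)C=12
F3 | step 5 | siloxycyclopropane from F2, methylene C1 bridging C2 and C10 on the face anti to the C9 chain | C[Si](C)(C)O[C@@]12CC(C)(C)[C@H]3CC=C(C)[C@@H](CC[C@@H](C)CCO[Si](C(C)C)(C(C)C)C(C)C)[C@@]13C2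
F4 | step 5 | ring-enlarged 10-chloro ketone (β-chloro ketone; C10 configuration immaterial) | O=C1CC(C)(C)[C@H]2CC=C(C)[C@@H](CC[C@@H](C)CCO[Si](C(C)C)(C(C)C)C(C)C)[C@@]2(Cl)C1
F5 | step 7 | cyclopropyl ketone from 12, methylene bridging C1 and C10 on the face anti to the C9 chain | O=C1CC(C)(C)[C@H]2CC=C(C)[C@@H](CC[C@@H](C)CCO[Si](C(C)C)(C(C)C)C(C)C)[C@]23C[C@@H]31
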